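**Retrosynthetic overview**
1. Target ⇐ γ-oxygenation with O2 of the Diels–Alder dimer, a β,γ-unsaturated methyl ketone (installs C1–OH and moves the alkene to C2=C3).
2. Dimer ⇐ two enyne lactones + two methyl vinyl ketones in one flask: enyne ring-closing metathesis/cross-metathesis (both seven-membered rings), then head-to-tail [4+2] homodimerisation (cyclohexene and spiro centre).
3. Enyne lactone ⇐ Pd cyclocarbonylation of an anti-homopropargylic alcohol (α-methylene lactone from alkyne + CO), then C-desilylation.
4. Anti-homopropargylic alcohol ⇐ β-alkynyl aldehyde (C10 from Rh conjugate alkynylation of crotonaldehyde) + chiral propargylic mesylate (Marshall addition sets C7/C8).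
5. Ring order: lactone → seven-membered rings B and E → cyclohexene C (the last three rings in one operation).

Assumptions: the SMILES is taken literally (both halves are (3aS,7S,8aR) trans-lactones with the C10 methyl cis to C8–O); (R)-DTBM-SEGPHOS is taken to give the (S)-aldehyde of step 1, (R)-TRIP the (R)-carbinol of step 2, and the Marshall addition is taken to run with overall inversion at the propargylic carbon. If a sense is reversed, the antipodal catalyst or mesylate is used.

Numbering in the text: xanthane numbering for each half (C1 ring carbon bearing the side chain, C2–C3–C4(=O)–C15 side chain, C5, C6, C7, C8 (C–O), C9, C10 (C–CH3), C11/C13 methylene lactone, C12 lactone C=O). Primed atoms belong to the half whose lactone becomes spiro. Rings: A methylene lactone and B seven-membered ring of the diene half, C cyclohexene, D spiro lactone and E cycloheptene of the dienophile half.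

**Route**

Step 1
Reactants: 1 (E)-but-2-enal (crotonaldehyde); 2 ethynyl[tri(propan-2-yl)]silane
Product: 3 (3S)-3-methyl-5-[tri(propan-2-yl)silyl]pent-4-ynal
Conditions: [Rh(OAc)(C2H4)2]2 (2.5 mol %), (R)-DTBM-SEGPHOS (6 mol %), MeOH, 40 °C
Reagents that add atoms: none
Why: Rh-catalysed asymmetric conjugate alkynylation of an enal, in which the bulky silylalkyne and bulky bisphosphine suppress alkyne dimerisation and 1,2-addition and the chiral alkynyl-rhodium adds to one enantioface to set C10 as (S); the silyl cap also keeps this alkyne silent until step 6.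

Step 2
Reactants: 4 3-(trimethylsilyl)prop-2-ynal; 5 2-(prop-2-en-1-yl)-4,4,5,5-tetramethyl-1,3,2-dioxaborolane
Product: 7 (3R)-hex-5-en-1-yn-3-ol, via borate ester 6 (not isolated)
Conditions: (R)-TRIP [(R)-3,3'-bis(2,4,6-triisopropylphenyl)-1,1'-binaphthyl-2,2'-diyl hydrogen phosphate] (5 mol %), toluene, −30 °C; then K2CO3 (0.2 equiv), MeOH, 25 °C
Reagents that add atoms: none
Why: Chiral phosphoric acid-catalysed allylboration through a closed chair transition state sets the carbinol centre (R), and methanolysis in the same flask cleaves the O–B and C(sp)–Si bonds; any minor enantiomer ends up as a separable diastereomer after step 4.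

Step 3
Reactants: 7 (3R)-hex-5-en-1-yn-3-ol
Product: 8 (3R)-hex-5-en-1-yn-3-yl methanesulfonate
Conditions: MsCl (1.2 equiv), Et3N (1.5 equiv), CH2Cl2, −78 to 0 °C; used without chromatography
Reagents that add atoms: methanesulfonyl chloride, CS(=O)(=O)Cl
Why: O-sulfonylation does not touch the C–O bond, so the (R) configuration is retained.

Step 4
Reactants: 3 (3S)-3-methyl-5-[tri(propan-2-yl)silyl]pent-4-ynal; 8 (3R)-hex-5-en-1-yn-3-yl methanesulfonate
Product: 9 (3S,4R,6S)-6-methyl-3-(prop-2-en-1-yl)-8-[tri(propan-2-yl)silyl]octa-1,7-diyn-4-ol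
Conditions: Pd(OAc)2 (5 mol %), PPh3 (5 mol %), InI (1.4 equiv), THF/HMPA 3:1, 0 °C to rt; aq. NH4Cl
Reagents that add atoms: none
Why: Marshall propargylation, in which anti-SN2' oxidative addition of zerovalent palladium, transmetalation to indium and a closed SE2' transition state transfer the mesylate chirality to C7 (S, overall inversion) and give the anti C7/C8 adduct (C8 R) under reagent control, the remote C10 centre having no say.

Step 5
Reactants: 9 (3S,4R,6S)-6-methyl-3-(prop-2-en-1-yl)-8-[tri(propan-2-yl)silyl]octa-1,7-diyn-4-ol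
Product: 10 (4S,5R)-3-methylidene-5-{(2S)-2-methyl-4-[tri(propan-2-yl)silyl]but-3-yn-1-yl}-4-(prop-2-en-1-yl)oxolan-2-one
Conditions: PdCl2 (5 mol %), SnCl2 (5 mol %), PPh3 (10 mol %), CO (8 atm), MeCN, 75 °C
Reagents that add atoms: carbon monoxide, [C-]#[O+]
Why: Hydroxyl-directed Pd cyclocarbonylation (alkoxycarbonyl-palladium formation, intramolecular syn addition to the terminal alkyne, protonolysis) closes the α-methylene-γ-butyrolactone without touching C7 or C8, so the anti alcohol gives the trans lactone, while the silyl-capped internal alkyne cannot compete for six-ring closure.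

Step 6
Reactants: 10 (4S,5R)-3-methylidene-5-{(2S)-2-methyl-4-[tri(propan-2-yl)silyl]but-3-yn-1-yl}-4-(prop-2-en-1-yl)oxolan-2-one
Product: 11 (4S,5R)-3-methylidene-5-[(2S)-2-methylbut-3-yn-1-yl]-4-(prop-2-en-1-yl)oxolan-2-one
Conditions: Bu4NF (1.2 equiv), AcOH (1.2 equiv), THF, 0 °C to rt
Reagents that add atoms: none
Why: Fluoride-induced C(sp)–Si cleavage, with acetic acid buffering to protect the methylene lactone from conjugate addition or isomerisation; no stereocentre is involved.

Step 7
Reactants: 11 (4S,5R)-3-methylidene-5-[(2S)-2-methylbut-3-yn-1-yl]-4-(prop-2-en-1-yl)oxolan-2-one (2 molecules per product); 12 but-3-en-2-one (methyl vinyl ketone)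
Product: 15 Diels–Alder dimer (pentacyclic β,γ-unsaturated ketone with C1=C2 and C3–H), via vinyl triene 13 (not isolated), via monomer 14 (not isolated)
Conditions: second-generation Hoveyda–Grubbs catalyst RuCl2(H2IMes)(=CH–C6H4–2-OiPr) (10 mol %), 12 (6 equiv), CH2Cl2 (0.01 M), 40 °C, 12 h; then strip CH2Cl2 and excess 12, toluene (3 M), BHT (5 mol %), 105 °C, 72 h, sealed tube, Ar
Reagents that add atoms: none
Why: Domino ring-closing enyne metathesis/cross-metathesis (exo closure of the allyl alkene onto the alkyne gives the seven-membered ring and diene 13, whose vinyl group cross-metathesises with 12 to the E-dienone 14 while the electron-poor methylene lactone is spared) followed by a thermal head-to-tail Diels–Alder homodimerisation in which the methylene lactone of one 14 adds exo (lactone C=O away from the diene, as usual for α-methylene-γ-butyrolactones) through its face anti to C6' (sets C11') to the C5=C1–C2=C3 diene of a second 14, C13' bonding to C5 on the ring B face cis to C8–O and the C10 methyl (sets C5, and C3 transiently), the only diene face on which the dienophile keeps both its exo mode and its anti-C6' face; the C5/C3-epimeric endo adduct is the expected by-product and is removed by chromatography.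

Step 8
Reactants: 15 Diels–Alder dimer
Product: 17 target CNP0168949.4, via C1 hydroperoxide 16 (not isolated)
Conditions: O2 (1 atm), DBU (1.0 equiv), P(OEt)3 (2.0 equiv), MeCN, −20 to 0 °C
Reagents that add atoms: dioxygen, O=O
Why: Base-mediated autoxidation of a β,γ-unsaturated ketone with in situ phosphite reduction, in which DBU removes the doubly activated C3–H, O2 adds at the γ-carbon C1 (C3 is shielded by the spiro centre) from the convex face of the cis-fused B/C bicycle, cis to C5–H and C10–H and anti to C13' and the C10 methyl, and the alkene moves to C2=C3, erasing the C3 centre.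

**Compound list**
1 | (E)-but-2-enal | C/C=C/C=O | starting material
2 | ethynyl[tri(propan-2-yl)]silane | C#C[Si](C(C)C)(C(C)C)C(C)C | starting material
3 | (3S)-3-methyl-5-[tri(propan-2-yl)silyl]pent-4-ynal | O=CC[C@H](C)C#C[Si](C(C)C)(C(C)C)C(C)C | intermediate
4 | 3-(trimethylsilyl)prop-2-ynal | O=CC#C[Si](C)(C)C | starting material
5 | 2-(prop-2-en-1-yl)-4,4,5,5-tetramethyl-1,3,2-dioxaborolane | C=CCB1OC(C)(C)C(C)(C)O1 | starting material
6 | 2-{[(3R)-1-(trimethylsilyl)hex-5-en-1-yn-3-yl]oxy}-4,4,5,5-tetramethyl-1,3,2-dioxaborolane | C=CC[C@@H](OB1OC(C)(C)C(C)(C)O1)C#C[Si](C)(C)C | intermediate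
7 | (3R)-hex-5-en-1-yn-3-ol | C=CC[C@@H](O)C#C | intermediate
8 | (3R)-hex-5-en-1-yn-3-yl methanesulfonate | C=CC[C@@H](OS(C)(=O)=O)C#C | intermediate
9 | (3S,4R,6S)-6-methyl-3-(prop-2-en-1-yl)-8-[tri(propan-2-yl)silyl]octa-1,7-diyn-4-ol | C=CC[C@@H](C#C)[C@H](O)C[C@H](C)C#C[Si](C(C)C)(C(C)C)C(C)C | intermediate
10 | (4S,5R)-3-methylidene-5-{(2S)-2-methyl-4-[tri(propan-2-yl)silyl]but-3-yn-1-yl}-4-(prop-2-en-1-yl)oxolan-2-one | C=C1C(=O)O[C@H](C[C@H](C)C#C[Si](C(C)C)(C(C)C)C(C)C)[C@H]1CC=C | intermediate
11 | (4S,5R)-3-methylidene-5-[(2S)-2-methylbut-3-yn-1-yl]-4-(prop-2-en-1-yl)oxolan-2-one | C=C1C(=O)O[C@H](C[C@H](C)C#C)[C@H]1CC=C | intermediate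
12 | but-3-en-2-one | CC(=O)C=C | starting material
13 | (3aS,7S,8aR)-6-ethenyl-7-methyl-3-methylidene-3,3a,4,7,8,8a-hexahydro-2H-cyclohepta[b]furan-2-one | C=C1C(=O)O[C@@H]2C[C@H](C)C(C=C)=CC[C@@H]12 | intermediate
14 | (3aS,7S,8aR)-7-methyl-3-methylidene-6-[(1E)-3-oxobut-1-en-1-yl]-3,3a,4,7,8,8a-hexahydro-2H-cyclohepta[b]furan-2-one | C=C1C(=O)O[C@@H]2C[C@H](C)C(/C=C/C(C)=O)=CC[C@@H]12 | intermediate
15 | Diels–Alder dimer: the target skeleton without the C1 hydroxyl, C1=C2 alkene, C3–H bearing the acetyl cis to C7' and C6; C5–H, C8–H, C10–H on one face of ring B, C13', C8–O and the C10 methyl on the other | C=C1C(=O)O[C@@H]2C[C@H](C)C3=C[C@H](C(C)=O)[C@]4(C[C@@H]3C[C@@H]12)C(=O)O[C@@H]1C[C@H](C)C(/C=C/C(C)=O)=CC[C@H]14 | intermediate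
16 | C1 hydroperoxide of the target (OOH in place of OH) | C=C1C(=O)O[C@@H]2C[C@H](C)[C@]3(OO)C=C(C(C)=O)[C@]4(C[C@@H]3C[C@@H]12)C(=O)O[C@@H]1C[C@H](C)C(/C=C/C(C)=O)=CC[C@H]14 | intermediate
17 | CNP0168949.4 | C=C1C(=O)O[C@@H]2C[C@H](C)[C@]3(O)C=C(C(C)=O)[C@]4(C[C@@H]3C[C@@H]12)C(=O)O[C@@H]1C[C@H](C)C(/C=C/C(C)=O)=CC[C@H]14 | target

**Step count**
Total: 8 steps. Longest linear sequence: 7 steps (steps 2 to 8, from 4); step 1 is the convergent branch.

**Steps most likely to fail, with fallbacks**

Most at risk is step 7.
- The needed diene face is the more folded face of ring B (axial C7–H and C9–H point there), so the required adduct competes with the C5/C3-epimeric endo adduct through the open face; the ratio cannot be predicted with confidence and the needed isomer may not be the major one.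
- 15 still carries a diene and a methylene lactone, so it can oligomerise; the thermal stage should be stopped at partial conversion and 14 recycled.
- Ruthenium residues at 105 °C may isomerise alkenes.
- Fallback (sets out from 11, returns at 15): stop after the metathesis stage and isolate 14. Combine 14 as the diene with 11 as a pure dienophile (3 equiv, recoverable; it has no diene, so oligomers cannot form) at 12 kbar in CH2Cl2 at 25 °C to give the enyne-bearing cross-adduct F1. Ring E is then closed last: second-generation Hoveyda–Grubbs catalyst and 12 in CH2Cl2 at 40 °C take F1 through the vinyl triene F2 to 15. This addresses oligomerisation and the ruthenium problem; the diene-face ratio is not expected to improve, so separation of the C5 epimer is still needed.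

Second is step 8.
- O2 may also attack C3 or the enolisable methyl ketones.
- DBU may add to or isomerise the methylene lactone.
- Fallback (sets out from 15, returns at 17): soft enolisation with TBSOTf/Et3N in CH2Cl2 at −78 °C gives the silyl dienol ether F3 (C1=C2–C3=C4–OSi). A vinylogous Rubottom oxidation (mCPBA, NaHCO3, CH2Cl2, −40 °C, aqueous work-up) epoxidises the distal C1=C2 bond from the same convex face and collapses to 17 without any amine base.

Third is step 5.
- Palladium hydrides may isomerise or carbonylate the allyl group.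
- The 1,5-enyne may cycloisomerise.
- Turnover under Norton-type conditions may be low.
- Fallback (sets out from 9, returns at 10): Markovnikov hydroiodination of the terminal alkyne (B-iodo-9-borabicyclo[3.3.1]nonane, pentane, −20 °C, then AcOH) gives the 2-iodoalkene F4. Carbonylative lactonisation through oxidative addition rather than alkoxycarbonyl-palladium (Pd(PPh3)4 5 mol %, CO 1 atm, Et3N, MeCN, 60 °C) then closes 10.

**Further compounds**
F1 | step 7 | cross-adduct of 14 (diene) and 11 (dienophile): 15 with ring E still open as the C7' allyl and C8' (2S)-2-methylbut-3-ynyl groups | C=C1C(=O)O[C@@H]2C[C@H](C)C3=C[C@H](C(C)=O)[C@]4(C[C@@H]3C[C@@H]12)C(=O)O[C@H](C[C@H](C)C#C)[C@H]4CC=C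
F2 | step 7 | 15 with a vinyl group at C1' in place of the 3-oxobutenyl chain | C=C1C(=O)O[C@@H]2C[C@H](C)C3=C[C@H](C(C)=O)[C@]4(C[C@@H]3C[C@@H]12)C(=O)O[C@@H]1C[C@H](C)C(C=C)=CC[C@H]14
F3 | step 8 | tert-butyldimethylsilyl dienol ether of 15 (C1=C2–C3=C4(OSi)–CH3, enol ether geometry not controlled) | C=C1C(=O)O[C@@H]2C[C@H](C)C3=CC(=C(C)O[Si](C)(C)C(C)(C)C)[C@]4(C[C@@H]3C[C@@H]12)C(=O)O[C@@H]1C[C@H](C)C(/C=C/C(C)=O)=CC[C@H]14
F4 | step 5 | 2-iodoalkene from 9 (C≡CH replaced by C(I)=CH2, other centres unchanged) | C=CC[C@@H](C(I)=C)[C@H](O)C[C@H](C)C#C[Si](C(C)C)(C(C)C)C(C)C
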